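**Plan**

Ring numbering used here: C1 = quaternary carbon, C2 = CH–CH2OAr, C3 = C–Me, C4 = ring =CH, C5 = CH–isopropenyl, C6 = CH2.

- Retrosynthetic cuts, in order: (i) the aryl ether O–CH2 bond (Mitsunobu with umbelliferone); (ii) the C2–CH2O bond together with the C3=C4 alkene, by a retro-[2,3] Wittig–Still shift to a C4 allylic alcohol with a C2=C3 alkene; (iii) the ring bonds C4–C5 and C6–C1, by a Diels–Alder reaction of a 1-silyloxy diene with methyl vinyl ketone.
- Enabling feature: the cyclohexene alkene lies one bond away from the Diels–Alder position, and the larger groups on C1, C2 and C5 are all cis. An endo adduct of an (E,E)-1-oxy diene followed by a suprafacial 1,3-shift from the C4 oxygen to C2 gives exactly this pattern. The same oxygen turns the regiochemistry so that the CH2 carbon (C6) meets the quaternary carbon.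
- Forward order: the chain is built first (pentynol, two carboaluminations with an ethynylation between them, dienylboronate, silyl dienol ether). The only carbocycle then arises in the cycloaddition, followed by isopropenyl formation, the [2,3] shift, coumarin attachment and oxidation to the acid.
- Stereochemistry: C1 comes from the E alkene set by the first carboalumination; C5 and the temporary C4–O centre come from endo addition to the enone face selected by a chiral oxazaborolidinium catalyst; C2 comes from C4–O through the [2,3] shift.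

Key step: step 6

Assumption: the enone is taken to bind the (R)-oxazaborolidinium ion as in the α-C–H···O model for enones and acrylates, which leaves the re face of the enone α-carbon open; that face leads to adduct 10 as drawn.

**Route**

Step 1
Reactants: 1 pent-4-yn-1-ol
Product: 2 tert-butyl(pent-4-yn-1-yloxy)diphenylsilane
Conditions: TBDPSCl, imidazole, DMF, 0 °C to rt
Reagents that add atoms: tert-butyl(chloro)diphenylsilane, CC(C)(C)[Si](Cl)(c1ccccc1)c1ccccc1
Why: Imidazole-promoted silylation of a primary alcohol (silyl ether protection); the TBDPS ether should survive Me3Al, Lewis acids, mild acid, KH and n-BuLi and is removed last with fluoride.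

Step 2
Reactants: 2 tert-butyl(pent-4-yn-1-yloxy)diphenylsilane
Product: 4 tert-butyl{[(4E)-5-iodo-4-methylpent-4-en-1-yl]oxy}diphenylsilane, via alkenylalane 3 (not isolated)
Conditions: Me3Al, Cp2ZrCl2 (cat.), CH2Cl2, 0 °C to rt; then I2, THF, −30 to 0 °C
Reagents that add atoms: trimethylaluminium, C[Al](C)C; iodine, II
Why: Negishi zirconium-catalysed carboalumination adds methyl and aluminium syn across the terminal alkyne with aluminium on the terminal carbon, and iodinolysis retains geometry, so the E alkene (iodine cis to methyl) should form; no stereocentre is made.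

Step 3
Reactants: 4 tert-butyl{[(4E)-5-iodo-4-methylpent-4-en-1-yl]oxy}diphenylsilane
Product: 5 tert-butyl{[(4E)-4-methylhept-4-en-6-yn-1-yl]oxy}diphenylsilane
Conditions: HC≡CMgBr, ZnBr2, THF, 0 °C (ethynylzinc bromide); Pd(PPh3)4 (cat.), THF, rt
Reagents that add atoms: ethynylmagnesium bromide, C#C[Mg]Br
Why: Negishi cross-coupling of an alkenyl iodide with ethynylzinc bromide retains alkene geometry and should give the terminal enyne directly.

Step 4
Reactants: 5 tert-butyl{[(4E)-4-methylhept-4-en-6-yn-1-yl]oxy}diphenylsilane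
Product: 7 tert-butyl{[(4E,6E)-4,6-dimethyl-7-(4,4,5,5-tetramethyl-1,3,2-dioxaborolan-2-yl)hepta-4,6-dien-1-yl]oxy}diphenylsilane, via dienylalane 6 (not isolated)
Conditions: Me3Al, Cp2ZrCl2 (cat.), CH2Cl2, 0 °C to rt; then iPrOBpin, THF, 0 °C to rt
Reagents that add atoms: trimethylaluminium, C[Al](C)C; 2-isopropoxy-4,4,5,5-tetramethyl-1,3,2-dioxaborolane, CC(C)OB1OC(C)(C)C(C)(C)O1
Why: A second Negishi carboalumination on the conjugated enyne is again syn and terminal-selective, and aluminium-to-boron transmetallation with an alkoxyboronate retains geometry, which should give the (E,E)-dienylboronate.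

Step 5
Reactants: 7 tert-butyl{[(4E,6E)-4,6-dimethyl-7-(4,4,5,5-tetramethyl-1,3,2-dioxaborolan-2-yl)hepta-4,6-dien-1-yl]oxy}diphenylsilane
Product: 8 tert-butyl({(4E,6E)-4,6-dimethyl-7-[(triethylsilyl)oxy]hepta-4,6-dien-1-yl}oxy)diphenylsilane
Conditions: Et3SiOH, Cu(OAc)2 (2 equiv), pyridine, 4 Å MS, CH2Cl2, air, rt
Reagents that add atoms: triethylsilanol, CC[Si](O)(CC)CC
Why: Chan–Lam-type copper-promoted C–O coupling of an alkenyl pinacol boronate with a silanol is stereoretentive, so the silyloxy group should end trans to the diene chain, the "outside" position needed in the cycloaddition.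

Step 6
Reactants: 8 tert-butyl({(4E,6E)-4,6-dimethyl-7-[(triethylsilyl)oxy]hepta-4,6-dien-1-yl}oxy)diphenylsilane; 9 but-3-en-2-one
Product: 10 1-[(1S,2S,5R)-5-(3-{[tert-butyl(diphenyl)silyl]oxy}propyl)-3,5-dimethyl-2-[(triethylsilyl)oxy]cyclohex-3-en-1-yl]ethan-1-one
Conditions: (3aR)-1-(2-methylphenyl)-3,3-diphenyltetrahydro-1H,3H-pyrrolo[1,2-c][1,3,2]oxazaborole (20 mol %), Tf2NH (17 mol %), CH2Cl2, −78 to −40 °C
Reagents that add atoms: none
Why: The enone is activated by O-coordination to the boron of the triflimide-generated oxazaborolidinium ion and adds to the silyl dienol ether in a concerted but asynchronous [4+2] cycloaddition, in which the methyl- and chain-bearing diene terminus (the vinylogous enol-ether carbon) leads onto the enone CH2 and the oxygen-bearing terminus closes onto the α-carbon. The closest known reaction type is the enantioselective Diels–Alder reaction of silyloxy dienes with enones and acrylates under cationic CBS-type oxazaborolidine catalysis. The one carbocycle is closed by this intermolecular suprafacial–suprafacial union of a four-carbon and a two-carbon fragment (a cycloaddition, with no tether and no separate cyclisation), and the methyl group on the inner diene carbon disfavours the s-trans conformer, which is what lets a diene with a fully substituted terminus react. The quaternary carbon follows from the E geometry of the trisubstituted alkene of 8 (chain outside, methyl inside) by suprafacial addition, the cis relation of silyloxy and acetyl from the endo transition state, and the absolute configuration from the catalyst, whose aryl group shields the si face of the enone α-carbon so that the diene adds to the re face. The step needs ortho regiochemistry, endo selectivity and ring closure in preference to open-chain Mukaiyama–Michael addition: the first is secured by the 1-silyloxy donor, which outweighs the three alkyl groups and makes the substituted terminus the nucleophilic one, the second by Lewis-acid activation at low temperature, and the third by the s-cis bias of the diene together with the non-nucleophilic triflimide counter-ion.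

Step 7
Reactants: 10 1-[(1S,2S,5R)-5-(3-{[tert-butyl(diphenyl)silyl]oxy}propyl)-3,5-dimethyl-2-[(triethylsilyl)oxy]cyclohex-3-en-1-yl]ethan-1-one
Product: 11 tert-butyl(3-{(1R,4S,5R)-1,3-dimethyl-5-(prop-1-en-2-yl)-4-[(triethylsilyl)oxy]cyclohex-2-en-1-yl}propoxy)diphenylsilane
Conditions: Zn, CH2Br2, TiCl4, THF–CH2Cl2, 0 °C to rt
Reagents that add atoms: dibromomethane, BrCBr
Why: Takai–Lombardo methylenation is non-basic, so the methyl ketone should become the isopropenyl group without epimerisation at the α-carbon or β-elimination of the silyloxy group.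

Step 8
Reactants: 11 tert-butyl(3-{(1R,4S,5R)-1,3-dimethyl-5-(prop-1-en-2-yl)-4-[(triethylsilyl)oxy]cyclohex-2-en-1-yl}propoxy)diphenylsilane
Product: 12 (1S,4R,6R)-4-(3-{[tert-butyl(diphenyl)silyl]oxy}propyl)-2,4-dimethyl-6-(prop-1-en-2-yl)cyclohex-2-en-1-ol
Conditions: PPTS (cat.), MeOH–CH2Cl2, 0 °C
Reagents that add atoms: none
Why: Acid-catalysed methanolysis cleaves a triethylsilyl ether far faster than a primary TBDPS ether (selective silyl ether cleavage), which should free only the allylic alcohol.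

Step 9
Reactants: 12 (1S,4R,6R)-4-(3-{[tert-butyl(diphenyl)silyl]oxy}propyl)-2,4-dimethyl-6-(prop-1-en-2-yl)cyclohex-2-en-1-ol
Product: 14 tributyl({[(1S,4R,6R)-4-(3-{[tert-butyl(diphenyl)silyl]oxy}propyl)-2,4-dimethyl-6-(prop-1-en-2-yl)cyclohex-2-en-1-yl]oxy}methyl)stannane, via potassium alkoxide 13 (not isolated)
Conditions: KH, 18-crown-6 (cat.), THF, 0 °C; then Bu3SnCH2I, rt
Reagents that add atoms: tributyl(iodomethyl)stannane, CCCC[Sn](CI)(CCCC)CCCC
Why: Williamson etherification of the potassium alkoxide with Still's iodomethylstannane; the C–O bond of the stereocentre is not touched.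

Step 10
Reactants: 14 tributyl({[(1S,4R,6R)-4-(3-{[tert-butyl(diphenyl)silyl]oxy}propyl)-2,4-dimethyl-6-(prop-1-en-2-yl)cyclohex-2-en-1-yl]oxy}methyl)stannane
Product: 17 [(1R,4S,6R)-6-(3-{[tert-butyl(diphenyl)silyl]oxy}propyl)-2,6-dimethyl-4-(prop-1-en-2-yl)cyclohex-2-en-1-yl]methanol, via lithiomethyl ether 15 (not isolated), via lithium alkoxide 16 (not isolated)
Conditions: n-BuLi, THF, −78 °C; then H2O
Reagents that add atoms: none
Why: Tin–lithium exchange gives an α-alkoxymethyllithium that undergoes the Still–Wittig [2,3]-sigmatropic rearrangement; the shift is suprafacial, so the CH2O carbon should arrive at the ring carbon next to the quaternary centre on the face that carried the oxygen (cis to the propyl chain and the isopropenyl group), while the alkene moves to its final place.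

Step 11
Reactants: 17 [(1R,4S,6R)-6-(3-{[tert-butyl(diphenyl)silyl]oxy}propyl)-2,6-dimethyl-4-(prop-1-en-2-yl)cyclohex-2-en-1-yl]methanol; 18 7-hydroxy-2H-chromen-2-one (umbelliferone)
Product: 19 7-{[(1R,4S,6R)-6-(3-{[tert-butyl(diphenyl)silyl]oxy}propyl)-2,6-dimethyl-4-(prop-1-en-2-yl)cyclohex-2-en-1-yl]methoxy}-2H-chromen-2-one
Conditions: PPh3, DIAD, THF, 0 °C to rt
Reagents that add atoms: none
Why: Mitsunobu etherification of a primary alcohol with an acidic phenol; the reacting carbon is not stereogenic and no stereocentre is touched.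

Step 12
Reactants: 19 7-{[(1R,4S,6R)-6-(3-{[tert-butyl(diphenyl)silyl]oxy}propyl)-2,6-dimethyl-4-(prop-1-en-2-yl)cyclohex-2-en-1-yl]methoxy}-2H-chromen-2-one
Product: 20 7-{[(1R,4S,6R)-6-(3-hydroxypropyl)-2,6-dimethyl-4-(prop-1-en-2-yl)cyclohex-2-en-1-yl]methoxy}-2H-chromen-2-one
Conditions: TBAF, AcOH, THF, rt
Reagents that add atoms: none
Why: Fluoride-induced desilylation; buffering with acetic acid should keep the coumarin lactone closed.

Step 13
Reactants: 20 7-{[(1R,4S,6R)-6-(3-hydroxypropyl)-2,6-dimethyl-4-(prop-1-en-2-yl)cyclohex-2-en-1-yl]methoxy}-2H-chromen-2-one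
Product: 22 3-[(1R,2R,5S)-1,3-dimethyl-2-{[(2-oxo-2H-chromen-7-yl)oxy]methyl}-5-(prop-1-en-2-yl)cyclohex-3-en-1-yl]propanoic acid, via aldehyde 21 (not isolated)
Conditions: TEMPO (cat.), PhI(OAc)2, MeCN–H2O, rt
Reagents that add atoms: water, O
Why: Oxoammonium oxidation (TEMPO with PhI(OAc)2) takes the primary alcohol through the aldehyde and its hydrate to the acid and should leave the alkenes, the aryl ether and the lactone untouched.

**Compound list**

1 | pent-4-yn-1-ol | C#CCCCO | starting material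
2 | tert-butyl(pent-4-yn-1-yloxy)diphenylsilane | C#CCCCO[Si](c1ccccc1)(c1ccccc1)C(C)(C)C | intermediate
3 | [(1E)-5-{[tert-butyl(diphenyl)silyl]oxy}-2-methylpent-1-en-1-yl]dimethylalane | C[Al](C)/C=C(\C)CCCO[Si](c1ccccc1)(c1ccccc1)C(C)(C)C | intermediate
4 | tert-butyl{[(4E)-5-iodo-4-methylpent-4-en-1-yl]oxy}diphenylsilane | I/C=C(\C)CCCO[Si](c1ccccc1)(c1ccccc1)C(C)(C)C | intermediate
5 | tert-butyl{[(4E)-4-methylhept-4-en-6-yn-1-yl]oxy}diphenylsilane | C#C/C=C(\C)CCCO[Si](c1ccccc1)(c1ccccc1)C(C)(C)C | intermediate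
6 | [(1E,3E)-7-{[tert-butyl(diphenyl)silyl]oxy}-2,4-dimethylhepta-1,3-dien-1-yl]dimethylalane | C[Al](C)/C=C(\C)/C=C(\C)CCCO[Si](c1ccccc1)(c1ccccc1)C(C)(C)C | intermediate
7 | tert-butyl{[(4E,6E)-4,6-dimethyl-7-(4,4,5,5-tetramethyl-1,3,2-dioxaborolan-2-yl)hepta-4,6-dien-1-yl]oxy}diphenylsilane | CC1(C)OB(/C=C(\C)/C=C(\C)CCCO[Si](c2ccccc2)(c2ccccc2)C(C)(C)C)OC1(C)C | intermediate
8 | tert-butyl({(4E,6E)-4,6-dimethyl-7-[(triethylsilyl)oxy]hepta-4,6-dien-1-yl}oxy)diphenylsilane | CC[Si](CC)(CC)O/C=C(\C)/C=C(\C)CCCO[Si](c1ccccc1)(c1ccccc1)C(C)(C)C | intermediate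
9 | but-3-en-2-one (methyl vinyl ketone) | CC(=O)C=C | starting material
10 | 1-[(1S,2S,5R)-5-(3-{[tert-butyl(diphenyl)silyl]oxy}propyl)-3,5-dimethyl-2-[(triethylsilyl)oxy]cyclohex-3-en-1-yl]ethan-1-one | CC(=O)[C@@H]1[C@H](O[Si](CC)(CC)CC)C(C)=C[C@](C)(CCCO[Si](c2ccccc2)(c2ccccc2)C(C)(C)C)C1 | intermediate
11 | tert-butyl(3-{(1R,4S,5R)-1,3-dimethyl-5-(prop-1-en-2-yl)-4-[(triethylsilyl)oxy]cyclohex-2-en-1-yl}propoxy)diphenylsilane | C=C(C)[C@@H]1[C@H](O[Si](CC)(CC)CC)C(C)=C[C@](C)(CCCO[Si](c2ccccc2)(c2ccccc2)C(C)(C)C)C1 | intermediate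
12 | (1S,4R,6R)-4-(3-{[tert-butyl(diphenyl)silyl]oxy}propyl)-2,4-dimethyl-6-(prop-1-en-2-yl)cyclohex-2-en-1-ol | C=C(C)[C@@H]1[C@H](O)C(C)=C[C@](C)(CCCO[Si](c2ccccc2)(c2ccccc2)C(C)(C)C)C1 | intermediate
13 | potassium (1S,4R,6R)-4-(3-{[tert-butyl(diphenyl)silyl]oxy}propyl)-2,4-dimethyl-6-(prop-1-en-2-yl)cyclohex-2-en-1-olate | C=C(C)[C@@H]1[C@H]([O-])C(C)=C[C@](C)(CCCO[Si](c2ccccc2)(c2ccccc2)C(C)(C)C)C1.[K+] | intermediate
14 | tributyl({[(1S,4R,6R)-4-(3-{[tert-butyl(diphenyl)silyl]oxy}propyl)-2,4-dimethyl-6-(prop-1-en-2-yl)cyclohex-2-en-1-yl]oxy}methyl)stannane | C=C(C)[C@@H]1[C@H](OC[Sn](CCCC)(CCCC)CCCC)C(C)=C[C@](C)(CCCO[Si](c2ccccc2)(c2ccccc2)C(C)(C)C)C1 | intermediate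
15 | ({[(1S,4R,6R)-4-(3-{[tert-butyl(diphenyl)silyl]oxy}propyl)-2,4-dimethyl-6-(prop-1-en-2-yl)cyclohex-2-en-1-yl]oxy}methyl)lithium | C=C(C)[C@@H]1[C@H](OC[Li])C(C)=C[C@](C)(CCCO[Si](c2ccccc2)(c2ccccc2)C(C)(C)C)C1 | intermediate
16 | lithium [(1R,4S,6R)-6-(3-{[tert-butyl(diphenyl)silyl]oxy}propyl)-2,6-dimethyl-4-(prop-1-en-2-yl)cyclohex-2-en-1-yl]methanolate | C=C(C)[C@@H]1C=C(C)[C@H](C[O-])[C@](C)(CCCO[Si](c2ccccc2)(c2ccccc2)C(C)(C)C)C1.[Li+] | intermediate
17 | [(1R,4S,6R)-6-(3-{[tert-butyl(diphenyl)silyl]oxy}propyl)-2,6-dimethyl-4-(prop-1-en-2-yl)cyclohex-2-en-1-yl]methanol | C=C(C)[C@@H]1C=C(C)[C@H](CO)[C@](C)(CCCO[Si](c2ccccc2)(c2ccccc2)C(C)(C)C)C1 | intermediate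
18 | 7-hydroxy-2H-chromen-2-one (umbelliferone) | O=c1ccc2ccc(O)cc2o1 | starting material
19 | 7-{[(1R,4S,6R)-6-(3-{[tert-butyl(diphenyl)silyl]oxy}propyl)-2,6-dimethyl-4-(prop-1-en-2-yl)cyclohex-2-en-1-yl]methoxy}-2H-chromen-2-one | C=C(C)[C@@H]1C=C(C)[C@H](COc2ccc3ccc(=O)oc3c2)[C@](C)(CCCO[Si](c4ccccc4)(c5ccccc5)C(C)(C)C)C1 | intermediate
20 | 7-{[(1R,4S,6R)-6-(3-hydroxypropyl)-2,6-dimethyl-4-(prop-1-en-2-yl)cyclohex-2-en-1-yl]methoxy}-2H-chromen-2-one | C=C(C)[C@@H]1C=C(C)[C@H](COc2ccc3ccc(=O)oc3c2)[C@](C)(CCCO)C1 | intermediate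
21 | 3-[(1R,2R,5S)-1,3-dimethyl-2-{[(2-oxo-2H-chromen-7-yl)oxy]methyl}-5-(prop-1-en-2-yl)cyclohex-3-en-1-yl]propanal | C=C(C)[C@@H]1C=C(C)[C@H](COc2ccc3ccc(=O)oc3c2)[C@](C)(CCC=O)C1 | intermediate
22 | 3-[(1R,2R,5S)-1,3-dimethyl-2-{[(2-oxo-2H-chromen-7-yl)oxy]methyl}-5-(prop-1-en-2-yl)cyclohex-3-en-1-yl]propanoic acid | C=C(C)[C@@H]1C=C(C)[C@H](COc2ccc3ccc(=O)oc3c2)[C@](C)(CCC(=O)O)C1 | target

**Step count and risks**

Total step count: 13. Longest linear sequence: 13 steps from pent-4-yn-1-ol (methyl vinyl ketone and umbelliferone are bought).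

Steps most likely to fail:

Step 6. The twisted diene with a fully substituted terminus may react too slowly, so that desilylation of the dienol ether or open-chain conjugate addition takes over, or the catalyst may give poor facial selectivity. The fallback replaces catalyst control by auxiliary control and sets out from 8. (4R)-4-Benzyl-1,3-oxazolidin-2-one is acylated with acryloyl chloride (n-BuLi, THF, −78 °C) to give (4R)-4-benzyl-3-(prop-2-enoyl)-1,3-oxazolidin-2-one F1. Its Me2AlCl chelate (CH2Cl2, −78 °C) is a far stronger dienophile and should add 8 endo on the α-carbon re face, opposite the benzyl group, to give (4R)-4-benzyl-3-{[(1S,2S,5R)-5-(3-{[tert-butyl(diphenyl)silyl]oxy}propyl)-3,5-dimethyl-2-[(triethylsilyl)oxy]cyclohex-3-en-1-yl]carbonyl}-1,3-oxazolidin-2-one F2. EtSLi (from EtSH and n-BuLi, THF, 0 °C) should then give S-ethyl (1S,2S,5R)-5-(3-{[tert-butyl(diphenyl)silyl]oxy}propyl)-3,5-dimethyl-2-[(triethylsilyl)oxy]cyclohex-3-ene-1-carbothioate F3, and Me2CuLi (Et2O, −78 °C) should convert the thioester into ketone 10, where the route is rejoined.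

Step 5. Protodeboronation or oxidative homocoupling of the dienylboronate, or hydrolysis of the triethylsilyl dienol ether during copper removal, may erode the material. The fallback sets out from 7. Oxidation with NaBO3·4H2O in THF–H2O should give (3E)-7-{[tert-butyl(diphenyl)silyl]oxy}-2,4-dimethylhept-3-enal F4 with the trisubstituted alkene untouched. Soft enolisation with Et3SiOTf and Et3N (CH2Cl2, −78 °C) should then give 8, where the route is rejoined; any Z enol ether formed would be inert in step 6.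

Step 10. Because the receiving carbon is flanked by the quaternary centre, a [1,2]-shift or simple protonation of the α-alkoxymethyllithium may compete with the [2,3]-shift. The fallback sets out from 12 and bypasses steps 9 and 10. Heating with Me2NCH(OMe)2 in xylene at 140 °C (Büchi [2,3]-rearrangement of the derived aminoalkoxycarbene, also suprafacial) should give (1R,4S,6R)-6-(3-{[tert-butyl(diphenyl)silyl]oxy}propyl)-N,N,2,6-tetramethyl-4-(prop-1-en-2-yl)cyclohex-2-ene-1-carboxamide F5. Reduction with LiBHEt3 in THF should then give alcohol 17, where the route is rejoined.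

Further compounds
F1 | step 6 | (4R)-4-benzyl-3-(prop-2-enoyl)-1,3-oxazolidin-2-one | C=CC(=O)N1[C@H](Cc2ccccc2)COC1=O
F2 | step 6 | (4R)-4-benzyl-3-{[(1S,2S,5R)-5-(3-{[tert-butyl(diphenyl)silyl]oxy}propyl)-3,5-dimethyl-2-[(triethylsilyl)oxy]cyclohex-3-en-1-yl]carbonyl}-1,3-oxazolidin-2-one | O=C([C@@H]1[C@H](O[Si](CC)(CC)CC)C(C)=C[C@](C)(CCCO[Si](c2ccccc2)(c2ccccc2)C(C)(C)C)C1)N1[C@H](Cc2ccccc2)COC1=O
F3 | step 6 | S-ethyl (1S,2S,5R)-5-(3-{[tert-butyl(diphenyl)silyl]oxy}propyl)-3,5-dimethyl-2-[(triethylsilyl)oxy]cyclohex-3-ene-1-carbothioate | CCSC(=O)[C@@H]1[C@H](O[Si](CC)(CC)CC)C(C)=C[C@](C)(CCCO[Si](c2ccccc2)(c2ccccc2)C(C)(C)C)C1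
F4 | step 5 | (3E)-7-{[tert-butyl(diphenyl)silyl]oxy}-2,4-dimethylhept-3-enal | O=CC(C)/C=C(\C)CCCO[Si](c1ccccc1)(c1ccccc1)C(C)(C)C
F5 | step 10 | (1R,4S,6R)-6-(3-{[tert-butyl(diphenyl)silyl]oxy}propyl)-N,N,2,6-tetramethyl-4-(prop-1-en-2-yl)cyclohex-2-ene-1-carboxamide | C=C(C)[C@@H]1C=C(C)[C@H](C(=O)N(C)C)[C@](C)(CCCO[Si](c2ccccc2)(c2ccccc2)C(C)(C)C)C1
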